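**Retrosynthetic overview**
1. Numbering: carbocycle C1 (CH bearing coumarin A), C2H=C3(Me), C4H2, C5Me2, C6H; carbinol C7 (bearing coumarin B). With C7 at the acid level, C7–C6–C1–C2=C3 is a γ,δ-unsaturated acid inside the cyclohexene, so C1–C6 is a Claisen bond and C3 was the carbinol carbon of an allylic ester.
2. C7–aryl B: addition of 8-magnesiated 5,7-dimethoxycoumarin to aldehyde 18, which comes from acid 15 through a thioester.
3. C1–C6 (key): acid 15 from the Z-styryl δ-lactone 12 (ring O, C7, C6, C5, C4, C3) by ring-contracting Ireland–Claisen rearrangement; the C3–O stereocentre is relayed to C1 and C6.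
4. Lactone 12 from alkyne 11 (Lindlar); 11 by Sonogashira coupling of ethynyl lactone 8 with 8-iodo-5,7-dimethoxycoumarin 10; 8 by asymmetric alkynylation of keto ester 3 (retro-Claisen of dimedone) and lactonisation.
5. Ring order: both coumarins are bought; the δ-lactone is closed in step 4 and contracted to the cyclohexene in step 8.

Key step: step 8

Assumptions: iodination of 5,7-dimethoxycoumarin is taken to occur at C8 (less hindered than C6, which lies between two methoxy groups), and the salen antipode that gives Si-face delivery in step 3 is taken as fixed by a pilot run with both antipodes.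

**Route**

Step 1
Reactants: 1 dimedone
Product: 2 3,3-dimethyl-5-oxohexanoic acid
Conditions: Ba(OH)2·8H2O, H2O, reflux; then aq. HCl
Reagents that add atoms: water, O
Why: Retro-Claisen cleavage of a cyclic 1,3-diketone, in which hydroxide adds to one carbonyl and the bond to the enolisable neighbour breaks, gives the δ-keto acid that already holds C3 with its methyl, C4, C5 with both methyls, C6 and C7.

Step 2
Reactants: 2 3,3-dimethyl-5-oxohexanoic acid
Product: 3 methyl 3,3-dimethyl-5-oxohexanoate
Conditions: MeOH, H2SO4 (cat.), reflux; aq. NaHCO3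
Reagents that add atoms: methanol, CO
Why: Fischer esterification masks the acid so that the organozinc of step 3 is not quenched, and any dimethyl ketal formed should revert to the ketone in the aqueous work-up.

Step 3
Reactants: 3 methyl 3,3-dimethyl-5-oxohexanoate; 4 trimethylsilylacetylene
Product: 6 methyl (5R)-5-hydroxy-3,3,5-trimethyl-7-(trimethylsilyl)hept-6-ynoate, via alkynylzinc 5 (not isolated)
Conditions: Me2Zn, salen ligand (20 mol%, antipode for Si-face delivery), toluene, rt; aq. NH4Cl
Reagents that add atoms: none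
Why: Zinc–salen-catalysed addition of the alkynylzinc 5, formed in the flask from 4 and Me2Zn, to the methyl ketone (catalytic asymmetric ketone alkynylation) should deliver the alkynyl group to the Si face because the catalyst distinguishes methyl from the neopentyl-like CH2CMe2 arm, which sets the tertiary carbinol as R, and the ester is inert to organozinc reagents.

Step 4
Reactants: 6 methyl (5R)-5-hydroxy-3,3,5-trimethyl-7-(trimethylsilyl)hept-6-ynoate
Product: 8 (6R)-6-ethynyl-4,4,6-trimethyloxan-2-one, via hydroxy acid 7 (not isolated)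
Conditions: LiOH, THF/MeOH/H2O, rt; 1 M HCl to pH 2; then EDC·HCl, DMAP (cat.), CH2Cl2, rt
Reagents that add atoms: lithium hydroxide (one carboxyl oxygen), [Li+].[OH-]
Why: Hydroxide cleaves the methyl ester and the C(sp)–Si bond in one operation, and carbodiimide activation of the acid then closes the δ-lactone on the tertiary hydroxyl (6-exo-trig acyl substitution favoured by the gem-dimethyl group) with retention, since the C–O bond at the stereocentre is never broken.

Step 5
Reactants: 9 5,7-dimethoxycoumarin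
Product: 10 8-iodo-5,7-dimethoxycoumarin
Conditions: NIS, TFA (cat.), MeCN, rt
Reagents that add atoms: N-iodosuccinimide, O=C1CCC(=O)N1I
Why: Electrophilic aromatic iodination of the doubly activated ring should take place at C8 (ortho to 7-OMe and O1, para to 5-OMe), the less hindered of the two activated positions.

Step 6
Reactants: 8 (6R)-6-ethynyl-4,4,6-trimethyloxan-2-one; 10 8-iodo-5,7-dimethoxycoumarin
Product: 11 (6R)-6-[(5,7-dimethoxy-2-oxo-2H-chromen-8-yl)ethynyl]-4,4,6-trimethyloxan-2-one
Conditions: Pd(PPh3)2Cl2 (cat.), CuI (cat.), Et3N, THF, 50 °C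
Reagents that add atoms: none
Why: Sonogashira coupling (oxidative addition of the aryl iodide, transmetalation from the copper acetylide of 8, reductive elimination) joins C1 to coumarin C8 under an amine base that leaves both lactones and the quaternary stereocentre untouched.

Step 7
Reactants: 11 (6R)-6-[(5,7-dimethoxy-2-oxo-2H-chromen-8-yl)ethynyl]-4,4,6-trimethyloxan-2-one
Product: 12 (6R)-6-[(Z)-2-(5,7-dimethoxy-2-oxo-2H-chromen-8-yl)ethenyl]-4,4,6-trimethyloxan-2-one
Conditions: H2 (1 atm), Lindlar catalyst (Pd/CaCO3–Pb), quinoline, EtOAc, rt, dark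
Reagents that add atoms: none
Why: Lindlar semihydrogenation adds one H2 in syn fashion on the poisoned palladium surface and so gives the Z alkene, while the hindered product alkene, the coumarin C3=C4 bond and the allylic C–O bond are expected to react much more slowly (uptake is stopped at one equivalent).

Step 8
Reactants: 12 (6R)-6-[(Z)-2-(5,7-dimethoxy-2-oxo-2H-chromen-8-yl)ethenyl]-4,4,6-trimethyloxan-2-one
Product: 15 (1R,6S)-6-(5,7-dimethoxy-2-oxo-2H-chromen-8-yl)-2,2,4-trimethylcyclohex-4-ene-1-carboxylic acid, via silyl ketene acetal 13 (not isolated), via silyl ester 14 (not isolated)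
Conditions: LiHMDS, TMSCl/Et3N (premixed), THF, −78 °C → rt; then toluene, 100 °C; then 1 M HCl, THF, rt
Reagents that add atoms: none
Why: LiHMDS with TMSCl present from the start deprotonates C6 and traps the enolate as the endocyclic O-silyl ketene acetal 13 (a base/chlorosilane protocol is chosen because a silyl triflate would ionise the tertiary, styryl-activated C3–O bond), and on heating the array C6=C7–O–C3–C2=C1 undergoes a concerted suprafacial [3,3] shift that forms C1–C6, breaks C3–O and moves the alkene to C2=C3, giving silyl ester 14 and, after hydrolysis, acid 15. The closest known reaction type is the ring-contracting Ireland–Claisen rearrangement of alkenyl lactone silyl ketene acetals to cycloalkenecarboxylic acids, including the six-ring-to-six-ring dioxanone-to-dihydropyran case. The cyclohexene closes by pericyclic C–C bond formation in which C1–C2 becomes the third two-atom bridge between C3 and C6; because C4–C5 already tie C3 to C6, only a boat (bicyclo[2.2.2]octane-like) transition state is possible, and the lactone opens as the carbocycle closes. C6 is set by the C3–O centre, since the styryl arm can reach only the ketene acetal face on its own side of the ring, so (R)-C3 gives (R)-C6 while C3 becomes sp2; C1 is set by the alkene geometry, since in the boat the Z-aryl group lies on the tether side of C1, which puts aryl A trans to the carboxyl group and gives (S)-C1. The step needs complete 1,3-chirality transfer and the trans C1/C6 relation, and both follow from the tether-enforced boat, the ring-fixed ketene acetal geometry and the stereodefined Z alkene of step 7. The cost is that aryl A leans against the C5 methyl groups in this boat, which is why heating in toluene is planned.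

Step 9
Reactants: 15 (1R,6S)-6-(5,7-dimethoxy-2-oxo-2H-chromen-8-yl)-2,2,4-trimethylcyclohex-4-ene-1-carboxylic acid
Product: 17 S-ethyl (1R,6S)-6-(5,7-dimethoxy-2-oxo-2H-chromen-8-yl)-2,2,4-trimethylcyclohex-4-ene-1-carbothioate, via acid chloride 16 (not isolated)
Conditions: (COCl)2, DMF (cat.), CH2Cl2, 0 °C → rt; then EtSH, pyridine, DMAP (cat.), 0 °C → rt
Reagents that add atoms: ethanethiol, CCS
Why: The hindered acid is activated as its acid chloride (Vilsmeier catalysis) and acylates ethanethiol under DMAP catalysis, with pyridine as base to keep ketene formation and thus epimerisation at C6 low, the trans isomer being in any case the more stable one.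

Step 10
Reactants: 17 S-ethyl (1R,6S)-6-(5,7-dimethoxy-2-oxo-2H-chromen-8-yl)-2,2,4-trimethylcyclohex-4-ene-1-carbothioate
Product: 18 (1R,6S)-6-(5,7-dimethoxy-2-oxo-2H-chromen-8-yl)-2,2,4-trimethylcyclohex-4-ene-1-carbaldehyde
Conditions: Et3SiH, 10% Pd/C, CH2Cl2, rt
Reagents that add atoms: none
Why: Fukuyama reduction (oxidative addition of Pd(0) into the C–S bond, hydride transfer from the silane, reductive elimination) stops at the aldehyde under neutral conditions that should spare the trisubstituted ring alkene, the coumarin and the C6 stereocentre.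

Step 11
Reactants: 18 (1R,6S)-6-(5,7-dimethoxy-2-oxo-2H-chromen-8-yl)-2,2,4-trimethylcyclohex-4-ene-1-carbaldehyde; 10 8-iodo-5,7-dimethoxycoumarin
Product: 20 IN0553 8-{(R)-hydroxy[(1R,6S)-6-(5,7-dimethoxy-2-oxo-2H-chromen-8-yl)-2,2,4-trimethylcyclohex-4-en-1-yl]methyl}-5,7-dimethoxy-2H-chromen-2-one, via arylmagnesium chloride 19 (not isolated)
Conditions: 10, i-PrMgCl·LiCl, THF, −20 °C; then 18, LaCl3·2LiCl (30 mol%), −20 → 0 °C; aq. NH4Cl
Reagents that add atoms: none
Why: Iodine–magnesium exchange at low temperature gives the functionalised aryl Grignard 19 without attack on its own lactone, and its 1,2-addition to the aldehyde, far more electrophilic than either coumarin, should follow a Felkin–Anh course in which the aryl group enters anti to the C6–C1 bond, past the equatorial C5 methyl rather than past aryl A, which gives the 7R carbinol.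

**Compound list**
1 | dimedone (5,5-dimethylcyclohexane-1,3-dione) | CC1(C)CC(=O)CC(=O)C1 | starting material
2 | 3,3-dimethyl-5-oxohexanoic acid | CC(=O)CC(C)(C)CC(=O)O | intermediate
3 | methyl 3,3-dimethyl-5-oxohexanoate | CC(=O)CC(C)(C)CC(=O)OC | intermediate
4 | trimethylsilylacetylene | C#C[Si](C)(C)C | starting material
5 | methyl[(trimethylsilyl)ethynyl]zinc | C[Zn]C#C[Si](C)(C)C | intermediate (not isolated)
6 | methyl (5R)-5-hydroxy-3,3,5-trimethyl-7-(trimethylsilyl)hept-6-ynoate | COC(=O)CC(C)(C)C[C@@](C)(O)C#C[Si](C)(C)C | intermediate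
7 | (5R)-5-hydroxy-3,3,5-trimethylhept-6-ynoic acid | OC(=O)CC(C)(C)C[C@@](C)(O)C#C | intermediate (not isolated)
8 | (6R)-6-ethynyl-4,4,6-trimethyloxan-2-one | O=C1CC(C)(C)C[C@@](C)(O1)C#C | intermediate
9 | 5,7-dimethoxycoumarin | COc1cc(OC)c2ccc(=O)oc2c1 | starting material
10 | 8-iodo-5,7-dimethoxycoumarin | COc1cc(OC)c2ccc(=O)oc2c1I | intermediate
11 | (6R)-6-[(5,7-dimethoxy-2-oxo-2H-chromen-8-yl)ethynyl]-4,4,6-trimethyloxan-2-one | O=C1CC(C)(C)C[C@@](C)(O1)C#Cc1c(OC)cc(OC)c2ccc(=O)oc12 | intermediate
12 | (6R)-6-[(Z)-2-(5,7-dimethoxy-2-oxo-2H-chromen-8-yl)ethenyl]-4,4,6-trimethyloxan-2-one | O=C1CC(C)(C)C[C@@](C)(O1)/C=C\c1c(OC)cc(OC)c2ccc(=O)oc12 | intermediate (key-step precursor)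
13 | 5,7-dimethoxy-8-{(Z)-2-[(2R)-2,4,4-trimethyl-6-(trimethylsilyloxy)-3,4-dihydro-2H-pyran-2-yl]ethenyl}-2H-chromen-2-one | C[Si](C)(C)OC1=CC(C)(C)C[C@@](C)(O1)/C=C\c1c(OC)cc(OC)c2ccc(=O)oc12 | intermediate (not isolated)
14 | trimethylsilyl (1R,6S)-6-(5,7-dimethoxy-2-oxo-2H-chromen-8-yl)-2,2,4-trimethylcyclohex-4-ene-1-carboxylate | COc1cc(OC)c2ccc(=O)oc2c1[C@H]1C=C(C)CC(C)(C)[C@@H]1C(=O)O[Si](C)(C)C | intermediate (not isolated)
15 | (1R,6S)-6-(5,7-dimethoxy-2-oxo-2H-chromen-8-yl)-2,2,4-trimethylcyclohex-4-ene-1-carboxylic acid | COc1cc(OC)c2ccc(=O)oc2c1[C@H]1C=C(C)CC(C)(C)[C@@H]1C(=O)O | intermediate (key-step product)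
16 | (1R,6S)-6-(5,7-dimethoxy-2-oxo-2H-chromen-8-yl)-2,2,4-trimethylcyclohex-4-ene-1-carbonyl chloride | COc1cc(OC)c2ccc(=O)oc2c1[C@H]1C=C(C)CC(C)(C)[C@@H]1C(Cl)=O | intermediate (not isolated)
17 | S-ethyl (1R,6S)-6-(5,7-dimethoxy-2-oxo-2H-chromen-8-yl)-2,2,4-trimethylcyclohex-4-ene-1-carbothioate | COc1cc(OC)c2ccc(=O)oc2c1[C@H]1C=C(C)CC(C)(C)[C@@H]1C(=O)SCC | intermediate
18 | (1R,6S)-6-(5,7-dimethoxy-2-oxo-2H-chromen-8-yl)-2,2,4-trimethylcyclohex-4-ene-1-carbaldehyde | COc1cc(OC)c2ccc(=O)oc2c1[C@H]1C=C(C)CC(C)(C)[C@@H]1C=O | intermediate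
19 | (5,7-dimethoxy-2-oxo-2H-chromen-8-yl)magnesium chloride (LiCl complex) | COc1cc(OC)c2ccc(=O)oc2c1[Mg]Cl | intermediate (not isolated)
20 | IN0553, 8-{(R)-hydroxy[(1R,6S)-6-(5,7-dimethoxy-2-oxo-2H-chromen-8-yl)-2,2,4-trimethylcyclohex-4-en-1-yl]methyl}-5,7-dimethoxy-2H-chromen-2-one | COc1cc(OC)c2ccc(=O)oc2c1[C@H]1C=C(C)CC(C)(C)[C@@H]1[C@@H](O)c1c(OC)cc(OC)c2ccc(=O)oc12 | target

**Totals**
Total step count: 11. Longest linear sequence: 10 steps (1 → 2 → 3 → 6 → 8 → 11 → 12 → 15 → 17 → 18 → 20).

**Steps most likely to fail**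

Step 8. Process at risk: in the boat the Z-aryl group is pressed against the C5 methyl groups, so the [3,3] shift may become slower than desilylation of the ketene acetal, ionisation of its tertiary allylic C–O bond or Z/E leakage. Fallback (sets out from 3, returns at 18): the same ring contraction is run through the uncrowded boat of the E alkene in the enantiomeric lactone series, and the carboxyl-bearing centre is corrected afterwards. Step 3 with the antipodal salen ligand gives methyl (5S)-5-hydroxy-3,3,5-trimethyl-7-(trimethylsilyl)hept-6-ynoate F1. The conditions of step 4 lead through (5S)-5-hydroxy-3,3,5-trimethylhept-6-ynoic acid F2 to (6S)-6-ethynyl-4,4,6-trimethyloxan-2-one F3. Zirconium-catalysed syn-hydroboration (HBpin, Cp2Zr(H)Cl cat.) gives the (E)-alkenylboronate (6S)-4,4,6-trimethyl-6-[(E)-2-(4,4,5,5-tetramethyl-1,3,2-dioxaborolan-2-yl)ethenyl]oxan-2-one F4, and Suzuki coupling with 10 (Pd(dppf)Cl2, CsF, dioxane) gives (6S)-6-[(E)-2-(5,7-dimethoxy-2-oxo-2H-chromen-8-yl)ethenyl]-4,4,6-trimethyloxan-2-one F5. Under the conditions of step 8 this should pass through its silyl ketene acetal F6 and the cis trimethylsilyl ester F7 to (1S,6S)-6-(5,7-dimethoxy-2-oxo-2H-chromen-8-yl)-2,2,4-trimethylcyclohex-4-ene-1-carboxylic acid F8, in which the aryl-bearing carbon already has the target configuration. The conditions of steps 9 and 10 convert it through the cis acid chloride F9 and the cis S-ethyl thioester F10 into the cis aldehyde F11, which DBU in CH2Cl2 should equilibrate at the formyl-bearing carbon to the more stable trans aldehyde 18.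

Step 3. Process at risk: insufficient discrimination between methyl and the CH2CMe2 arm of an unactivated dialkyl ketone, so that the enantiomeric excess is too low, or slow zincation of 4. Fallback (sets out from 3, returns at 8): resolution replaces asymmetric catalysis. Uncatalysed addition of ethynylmagnesium bromide (THF, −20 → 0 °C) gives racemic methyl 5-hydroxy-3,3,5-trimethylhept-6-ynoate F12 as its magnesium alkoxide, which should close in the flask to racemic 6-ethynyl-4,4,6-trimethyloxan-2-one F13. The enantiomers are separated by preparative chromatography on a polysaccharide chiral phase, and the R enantiomer is 8.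

Step 11. Process at risk: poor facial selectivity at the formyl group, which is flanked by the C5 methyls and aryl A, or enolisation of 18 by the hindered aryl Grignard.

Further compounds
F1 | step 8 | methyl (5S)-5-hydroxy-3,3,5-trimethyl-7-(trimethylsilyl)hept-6-ynoate | COC(=O)CC(C)(C)C[C@](C)(O)C#C[Si](C)(C)C
F2 | step 8 | (5S)-5-hydroxy-3,3,5-trimethylhept-6-ynoic acid | OC(=O)CC(C)(C)C[C@](C)(O)C#C
F3 | step 8 | (6S)-6-ethynyl-4,4,6-trimethyloxan-2-one | O=C1CC(C)(C)C[C@](C)(O1)C#C
F4 | step 8 | (6S)-4,4,6-trimethyl-6-[(E)-2-(4,4,5,5-tetramethyl-1,3,2-dioxaborolan-2-yl)ethenyl]oxan-2-one | O=C1CC(C)(C)C[C@](C)(O1)/C=C/B1OC(C)(C)C(C)(C)O1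
F5 | step 8 | (6S)-6-[(E)-2-(5,7-dimethoxy-2-oxo-2H-chromen-8-yl)ethenyl]-4,4,6-trimethyloxan-2-one | O=C1CC(C)(C)C[C@](C)(O1)/C=C/c1c(OC)cc(OC)c2ccc(=O)oc12
F6 | step 8 | 5,7-dimethoxy-8-{(E)-2-[(2S)-2,4,4-trimethyl-6-(trimethylsilyloxy)-3,4-dihydro-2H-pyran-2-yl]ethenyl}-2H-chromen-2-one | C[Si](C)(C)OC1=CC(C)(C)C[C@](C)(O1)/C=C/c1c(OC)cc(OC)c2ccc(=O)oc12
F7 | step 8 | trimethylsilyl (1S,6S)-6-(5,7-dimethoxy-2-oxo-2H-chromen-8-yl)-2,2,4-trimethylcyclohex-4-ene-1-carboxylate | COc1cc(OC)c2ccc(=O)oc2c1[C@H]1C=C(C)CC(C)(C)[C@H]1C(=O)O[Si](C)(C)C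
F8 | step 8 | (1S,6S)-6-(5,7-dimethoxy-2-oxo-2H-chromen-8-yl)-2,2,4-trimethylcyclohex-4-ene-1-carboxylic acid | COc1cc(OC)c2ccc(=O)oc2c1[C@H]1C=C(C)CC(C)(C)[C@H]1C(=O)O
F9 | step 8 | (1S,6S)-6-(5,7-dimethoxy-2-oxo-2H-chromen-8-yl)-2,2,4-trimethylcyclohex-4-ene-1-carbonyl chloride | COc1cc(OC)c2ccc(=O)oc2c1[C@H]1C=C(C)CC(C)(C)[C@H]1C(Cl)=O
F10 | step 8 | S-ethyl (1S,6S)-6-(5,7-dimethoxy-2-oxo-2H-chromen-8-yl)-2,2,4-trimethylcyclohex-4-ene-1-carbothioate | COc1cc(OC)c2ccc(=O)oc2c1[C@H]1C=C(C)CC(C)(C)[C@H]1C(=O)SCC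
F11 | step 8 | (1S,6S)-6-(5,7-dimethoxy-2-oxo-2H-chromen-8-yl)-2,2,4-trimethylcyclohex-4-ene-1-carbaldehyde | COc1cc(OC)c2ccc(=O)oc2c1[C@H]1C=C(C)CC(C)(C)[C@H]1C=O
F12 | step 3 | racemic methyl 5-hydroxy-3,3,5-trimethylhept-6-ynoate | COC(=O)CC(C)(C)CC(C)(O)C#C
F13 | step 3 | racemic 6-ethynyl-4,4,6-trimethyloxan-2-one | O=C1CC(C)(C)CC(C)(O1)C#C
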